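The fourteen-membered ring is numbered C1–C14: C4 bears C18H2O-malonyl, C8 the formyl carbon C19, C12 a methyl group, and C15 is the CMe2 carbon. The 2,2-dimethyltetrahydrofuran ring (O, C3, C2, C1, C15) is disconnected at O–C3, C2–C3 and C1–C15. Because C1 carries the ring methylene C14 beside C15, this ring is the product of a Prins–pinacol condensation. An aldehyde (C3, with the C4 stereocentre and the C5–C12 chain) condenses with 2-methylpent-4-ene-2,3-diol; C15 shifts from C14 to C1 and C14 is left as a formyl group. One operation joins both fragments and sets C3 and C1. Methylenation and a B-alkyl Suzuki–Miyaura macrocyclisation at C12–C13 close the carbocycle.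

Key step: step 13

Remark: the allylic diol of the key step is used as the racemate, because its only stereocentre (C14) becomes the sp2 formyl carbon there.

Step 1
Reactants: 1 (S)-4-benzyl-1,3-oxazolidin-2-one; 2 hex-5-enoyl chloride
Product: 3 (S)-4-benzyl-3-(hex-5-enoyl)-1,3-oxazolidin-2-one
Conditions: n-BuLi, THF, −78 °C; then 2, −78 → 0 °C
Reagents that add atoms: none
Why: N-acylation of the lithiated oxazolidinone by the acid chloride installs the Evans auxiliary that will control C4; no stereocentre is formed.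

Step 2
Reactants: 3 (S)-4-benzyl-3-(hex-5-enoyl)-1,3-oxazolidin-2-one
Product: 4 (S)-4-benzyl-3-[(R)-2-(hydroxymethyl)hex-5-enoyl]-1,3-oxazolidin-2-one
Conditions: TiCl4, i-Pr2NEt, CH2Cl2, 0 °C; then 1,3,5-trioxane, TiCl4, 0 °C
Reagents that add atoms: 1,3,5-trioxane, C1OCOCO1
Why: Evans-type hydroxymethylation, in which the chelated chlorotitanium (Z)-enolate should be attacked by TiCl4-activated formaldehyde on the face opposite the benzyl group, setting C4 and adding C18.

Step 3
Reactants: 4 (S)-4-benzyl-3-[(R)-2-(hydroxymethyl)hex-5-enoyl]-1,3-oxazolidin-2-one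
Product: 5 (S)-4-benzyl-3-[(R)-2-{[(tert-butyldiphenylsilyl)oxy]methyl}hex-5-enoyl]-1,3-oxazolidin-2-one
Conditions: t-BuPh2SiCl, imidazole, DMF, 23 °C
Reagents that add atoms: tert-butyl(chloro)diphenylsilane, CC(C)(C)[Si](Cl)(c1ccccc1)c1ccccc1
Why: Standard silylation of the primary alcohol; the bulky, acid-stable silyl ether later acts as the large group at C4 in the key step.

Step 4
Reactants: 5 (S)-4-benzyl-3-[(R)-2-{[(tert-butyldiphenylsilyl)oxy]methyl}hex-5-enoyl]-1,3-oxazolidin-2-one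
Product: 6 (R)-5-[(S)-4-benzyl-2-oxo-1,3-oxazolidin-3-yl]-4-{[(tert-butyldiphenylsilyl)oxy]methyl}-5-oxopentanal
Conditions: O3, CH2Cl2, −78 °C; then PPh3, −78 → 23 °C
Reagents that add atoms: ozone, [O-][O+]=O
Why: Ozonolysis with reductive work-up cleaves the only alkene of 5 to the C7 aldehyde and leaves the imide and the silyl ether untouched.

Step 5
Reactants: 7 3-[(tert-butyldimethylsilyl)oxy]propanal
Product: 8 (Z)-tert-butyl[(4-iodopent-3-en-1-yl)oxy]dimethylsilane
Conditions: EtPPh3I, n-BuLi, THF, 23 °C; I2, −78 °C; NaN(SiMe3)2, −20 °C; then 7, −78 → −20 °C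
Reagents that add atoms: ethyltriphenylphosphonium iodide, CC[P+](c1ccccc1)(c1ccccc1)c1ccccc1.[I-]; iodine, II
Why: Stork–Zhao olefination with the α-iodoethylidene ylide should give the (Z)-2-iodoalkene (iodine cis to the chain) under kinetic control, fixing the later C11=C12 geometry.

Step 6
Reactants: 8 (Z)-tert-butyl[(4-iodopent-3-en-1-yl)oxy]dimethylsilane
Product: 9 (Z)-4-iodopent-3-en-1-ol
Conditions: camphorsulfonic acid (cat.), MeOH, 23 °C
Reagents that add atoms: none
Why: Acid-catalysed methanolysis removes the primary silyl ether; the vinyl iodide is inert to it.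

Step 7
Reactants: 9 (Z)-4-iodopent-3-en-1-ol
Product: 10 (Z)-2,5-diiodopent-2-ene
Conditions: I2, PPh3, imidazole, CH2Cl2, 0 → 23 °C
Reagents that add atoms: iodine, II
Why: Appel-type iodination converts the primary alcohol into the primary iodide without touching the alkene geometry.

Step 8
Reactants: 10 (Z)-2,5-diiodopent-2-ene; 11 triethyl phosphonoacetate
Product: 12 ethyl (Z)-2-(diethoxyphosphoryl)-6-iodohept-5-enoate (racemic at C2)
Conditions: 11 (excess), NaH, THF/DMF, 0 °C; then 10, 50 °C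
Reagents that add atoms: none
Why: The sodium phosphonoacetate is C-alkylated by the primary iodide in a bimolecular substitution, whereas the vinyl iodide cannot react this way.

Step 9
Reactants: 6 (R)-5-[(S)-4-benzyl-2-oxo-1,3-oxazolidin-3-yl]-4-{[(tert-butyldiphenylsilyl)oxy]methyl}-5-oxopentanal; 12 ethyl (Z)-2-(diethoxyphosphoryl)-6-iodohept-5-enoate
Product: 13 ethyl (2E,6R)-7-[(S)-4-benzyl-2-oxo-1,3-oxazolidin-3-yl]-6-{[(tert-butyldiphenylsilyl)oxy]methyl}-2-[(Z)-4-iodopent-3-en-1-yl]-7-oxohept-2-enoate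
Conditions: LiCl, DBU, MeCN, 0 → 23 °C
Reagents that add atoms: none
Why: Horner–Wadsworth–Emmons olefination under Masamune–Roush conditions should give the (E)-trisubstituted enoate (ester trans to C6) and forms C7=C8; the imide α-centre is protected from enolisation by allylic strain.

Step 10
Reactants: 13 ethyl (2E,6R)-7-[(S)-4-benzyl-2-oxo-1,3-oxazolidin-3-yl]-6-{[(tert-butyldiphenylsilyl)oxy]methyl}-2-[(Z)-4-iodopent-3-en-1-yl]-7-oxohept-2-enoate
Product: 14 ethyl (2E,6S)-6-{[(tert-butyldiphenylsilyl)oxy]methyl}-7-hydroxy-2-[(Z)-4-iodopent-3-en-1-yl]hept-2-enoate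
Conditions: NaBH4, THF/H2O, 0 → 23 °C
Reagents that add atoms: none
Why: Borohydride reductive cleavage of the N-acyl oxazolidinone gives the primary alcohol and releases 1, while the enoate and vinyl iodide are inert and the bulky silyl group should not migrate, so C4 is kept.

Step 11
Reactants: 14 ethyl (2E,6S)-6-{[(tert-butyldiphenylsilyl)oxy]methyl}-7-hydroxy-2-[(Z)-4-iodopent-3-en-1-yl]hept-2-enoate
Product: 15 ethyl (2E,6R)-6-{[(tert-butyldiphenylsilyl)oxy]methyl}-2-[(Z)-4-iodopent-3-en-1-yl]-7-oxohept-2-enoate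
Conditions: Dess–Martin periodinane, NaHCO3, CH2Cl2, 0 → 23 °C
Reagents that add atoms: none
Why: Buffered Dess–Martin oxidation gives the α-branched C3 aldehyde under neutral conditions that should not epimerise C4; the aldehyde is used at once.

Step 12
Reactants: 16 methyl 2-hydroxybut-3-enoate (racemic)
Product: 17 2-methylpent-4-ene-2,3-diol (racemic)
Conditions: MeMgBr (excess), THF, 0 → 23 °C; aq. NH4Cl
Reagents that add atoms: methylmagnesium bromide, C[Mg]Br
Why: Double Grignard addition to the ester (after deprotonation of the hydroxyl) gives the tertiary carbinol C15 with its two methyl groups next to the allylic carbinol C14.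

Step 13
Reactants: 15 ethyl (2E,6R)-6-{[(tert-butyldiphenylsilyl)oxy]methyl}-2-[(Z)-4-iodopent-3-en-1-yl]-7-oxohept-2-enoate; 17 2-methylpent-4-ene-2,3-diol
Product: 19 ethyl (2E,6R)-6-{[(tert-butyldiphenylsilyl)oxy]methyl}-6-[(2R,4R)-4-formyl-5,5-dimethyloxolan-2-yl]-2-[(Z)-4-iodopent-3-en-1-yl]hex-2-enoate, via dioxolane acetal 18 (not isolated)
Conditions: 17 (1.5 equiv), camphorsulfonic acid (cat.), MgSO4, CH2Cl2, 23 °C; then SnCl4 (2.5 equiv), −78 → −20 °C, same flask
Reagents that add atoms: none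
Why: Acid-catalysed acetalisation gives dioxolane 18; SnCl4 binds the less hindered allylic oxygen and opens 18 to the (E)-oxocarbenium ion on the tertiary oxygen (this is where O–C3 is made), the vinyl terminus C2 adds to C3 through a six-membered chair (6-endo Prins closure, equivalent to a 2-oxonia-Cope [3,3] shift), and C15 then shifts from C14 to the electron-poor C1 (pinacol-type 1,2-shift, equivalent to a 5-(enolexo)-endo-trig aldol closure of the C1=C14 enol on the C15 oxocarbenium carbon), which contracts the six-membered array to the oxolane and leaves C14 as the formyl group. The closest known reaction type is the Prins–pinacol condensation of allylic diols with aldehydes to 3-acyltetrahydrofurans. C3 is set relative to C4 by Felkin–Anh addition to the oxocarbenium ion, with the C4–C18 bond and its bulky silyloxymethyl group anti to the incoming C2 and the smaller C5 chain inside; C1 is set relative to C3 by the chair, in which the C4 side chain is equatorial and C15 is delivered to the same alkene face as C3, so the formyl group and the side chain should come out cis, which is also the more stable arrangement next to the epimerisable aldehyde. The carbinol centre of 17 ends as the sp2 formyl carbon, so both enantiomers of 17 lead to the same product. The step needs facial selectivity at C3, ionisation toward the tertiary oxygen and inert bystander alkenes; the C4 stereocentre, the steric bias of the dioxolane and the electron-poor enoate and vinyl iodide should provide these.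

Step 14
Reactants: 19 ethyl (2E,6R)-6-{[(tert-butyldiphenylsilyl)oxy]methyl}-6-[(2R,4R)-4-formyl-5,5-dimethyloxolan-2-yl]-2-[(Z)-4-iodopent-3-en-1-yl]hex-2-enoate
Product: 20 ethyl (2E,6R)-6-{[(tert-butyldiphenylsilyl)oxy]methyl}-6-[(2R,4S)-4-ethenyl-5,5-dimethyloxolan-2-yl]-2-[(Z)-4-iodopent-3-en-1-yl]hex-2-enoate
Conditions: Ph3PCH3Br, KN(SiMe3)2, THF, 0 °C; then 19, −78 → 0 °C
Reagents that add atoms: methyltriphenylphosphonium bromide, C[P+](c1ccccc1)(c1ccccc1)c1ccccc1.[Br-]
Why: Wittig methylenation adds C13 to the hindered aldehyde at low temperature; the cis configuration at C1 is also the favoured one, so brief enolisation should not erode it.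

Step 15
Reactants: 20 ethyl (2E,6R)-6-{[(tert-butyldiphenylsilyl)oxy]methyl}-6-[(2R,4S)-4-ethenyl-5,5-dimethyloxolan-2-yl]-2-[(Z)-4-iodopent-3-en-1-yl]hex-2-enoate
Product: 22 ethyl (1R,3R,4R,7E,11Z)-18-[(tert-butyldiphenylsilyl)oxy]-3,15-epoxycembra-7,11-dien-19-oate, via alkylborane 21 (not isolated)
Conditions: 9-BBN-H, THF, 23 °C; then slow addition to PdCl2(dppf) ([1,1'-bis(diphenylphosphino)ferrocene]palladium dichloride, cat.), AsPh3, Cs2CO3, DMF/THF/H2O, 50 °C, high dilution
Reagents that add atoms: 9-borabicyclo[3.3.1]nonane, B1C2CCCC1CCC2 (its boron stays only in intermediate 21; product 22 keeps one hydrogen from it)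
Why: 9-BBN-H hydroborates only the monosubstituted alkene at C13, and the intramolecular B-alkyl Suzuki–Miyaura coupling with the (Z)-vinyl iodide should form C12–C13 with retention of alkene geometry and close the fourteen-membered ring.

Step 16
Reactants: 22 ethyl (1R,3R,4R,7E,11Z)-18-[(tert-butyldiphenylsilyl)oxy]-3,15-epoxycembra-7,11-dien-19-oate
Product: 23 (1R,3R,4R,7E,11Z)-18-[(tert-butyldiphenylsilyl)oxy]-3,15-epoxycembra-7,11-dien-19-ol
Conditions: i-Bu2AlH, CH2Cl2, −78 °C; Rochelle salt work-up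
Reagents that add atoms: none
Why: 1,2-Reduction of the conjugated ester by i-Bu2AlH gives the allylic alcohol without touching the alkenes or the silyl ether.

Step 17
Reactants: 23 (1R,3R,4R,7E,11Z)-18-[(tert-butyldiphenylsilyl)oxy]-3,15-epoxycembra-7,11-dien-19-ol
Product: 24 (1R,3R,4R,7E,11Z)-18-[(tert-butyldiphenylsilyl)oxy]-3,15-epoxycembra-7,11-dien-19-al
Conditions: MnO2, CH2Cl2, 23 °C
Reagents that add atoms: none
Why: MnO2 oxidises the allylic alcohol selectively to the (E)-enal, the more stable geometry.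

Step 18
Reactants: 24 (1R,3R,4R,7E,11Z)-18-[(tert-butyldiphenylsilyl)oxy]-3,15-epoxycembra-7,11-dien-19-al
Product: 25 (1R,3R,4R,7E,11Z)-18-hydroxy-3,15-epoxycembra-7,11-dien-19-al
Conditions: Bu4NF, AcOH, THF, 0 → 23 °C
Reagents that add atoms: none
Why: Acetic-acid-buffered fluoride cleaves the silyl ether to the C18 alcohol under conditions mild enough for the enal.

Step 19
Reactants: 25 (1R,3R,4R,7E,11Z)-18-hydroxy-3,15-epoxycembra-7,11-dien-19-al
Product: 26 3-{[(1R,3R,4R,7E,11Z)-19-oxo-3,15-epoxycembra-7,11-dien-18-yl]oxy}-3-oxopropanoic acid (CNP0170412.1)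
Conditions: Meldrum's acid, toluene, 90 °C
Reagents that add atoms: Meldrum's acid (2,2-dimethyl-1,3-dioxane-4,6-dione), CC1(C)OC(=O)CC(=O)O1
Why: Thermal alcoholysis of Meldrum's acid by the primary alcohol gives the malonic half ester directly with loss of acetone; without base the hindered enal should not condense.

Compound list
1 | (S)-4-benzyl-1,3-oxazolidin-2-one | O=C1N[C@@H](Cc2ccccc2)CO1 | starting material
2 | hex-5-enoyl chloride | C=CCCCC(=O)Cl | starting material
3 | (S)-4-benzyl-3-(hex-5-enoyl)-1,3-oxazolidin-2-one | C=CCCCC(=O)N1C(=O)OC[C@@H]1Cc1ccccc1 | intermediate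
4 | (S)-4-benzyl-3-[(R)-2-(hydroxymethyl)hex-5-enoyl]-1,3-oxazolidin-2-one | C=CCC[C@H](CO)C(=O)N1C(=O)OC[C@@H]1Cc1ccccc1 | intermediate
5 | (S)-4-benzyl-3-[(R)-2-{[(tert-butyldiphenylsilyl)oxy]methyl}hex-5-enoyl]-1,3-oxazolidin-2-one | C=CCC[C@H](CO[Si](c1ccccc1)(c1ccccc1)C(C)(C)C)C(=O)N1C(=O)OC[C@@H]1Cc1ccccc1 | intermediate
6 | (R)-5-[(S)-4-benzyl-2-oxo-1,3-oxazolidin-3-yl]-4-{[(tert-butyldiphenylsilyl)oxy]methyl}-5-oxopentanal | O=CCC[C@H](CO[Si](c1ccccc1)(c1ccccc1)C(C)(C)C)C(=O)N1C(=O)OC[C@@H]1Cc1ccccc1 | intermediate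
7 | 3-[(tert-butyldimethylsilyl)oxy]propanal | O=CCCO[Si](C)(C)C(C)(C)C | starting material
8 | (Z)-tert-butyl[(4-iodopent-3-en-1-yl)oxy]dimethylsilane | C/C(I)=C/CCO[Si](C)(C)C(C)(C)C | intermediate
9 | (Z)-4-iodopent-3-en-1-ol | C/C(I)=C/CCO | intermediate
10 | (Z)-2,5-diiodopent-2-ene | C/C(I)=C/CCI | intermediate
11 | triethyl phosphonoacetate | CCOC(=O)CP(=O)(OCC)OCC | starting material
12 | ethyl (Z)-2-(diethoxyphosphoryl)-6-iodohept-5-enoate (racemic at C2) | CCOC(=O)C(CC/C=C(/C)I)P(=O)(OCC)OCC | intermediate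
13 | ethyl (2E,6R)-7-[(S)-4-benzyl-2-oxo-1,3-oxazolidin-3-yl]-6-{[(tert-butyldiphenylsilyl)oxy]methyl}-2-[(Z)-4-iodopent-3-en-1-yl]-7-oxohept-2-enoate | C/C(I)=C/CC/C(C(=O)OCC)=C\CC[C@H](CO[Si](c1ccccc1)(c1ccccc1)C(C)(C)C)C(=O)N1C(=O)OC[C@@H]1Cc1ccccc1 | intermediate
14 | ethyl (2E,6S)-6-{[(tert-butyldiphenylsilyl)oxy]methyl}-7-hydroxy-2-[(Z)-4-iodopent-3-en-1-yl]hept-2-enoate | C/C(I)=C/CC/C(C(=O)OCC)=C\CC[C@H](CO[Si](c1ccccc1)(c1ccccc1)C(C)(C)C)CO | intermediate
15 | ethyl (2E,6R)-6-{[(tert-butyldiphenylsilyl)oxy]methyl}-2-[(Z)-4-iodopent-3-en-1-yl]-7-oxohept-2-enoate | C/C(I)=C/CC/C(C(=O)OCC)=C\CC[C@H](CO[Si](c1ccccc1)(c1ccccc1)C(C)(C)C)C=O | intermediate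
16 | methyl 2-hydroxybut-3-enoate (racemic) | C=CC(O)C(=O)OC | starting material
17 | 2-methylpent-4-ene-2,3-diol (racemic) | CC(C)(O)C(O)C=C | intermediate
18 | ethyl (2E,6R)-6-{[(tert-butyldiphenylsilyl)oxy]methyl}-6-(4,4-dimethyl-5-ethenyl-1,3-dioxolan-2-yl)-2-[(Z)-4-iodopent-3-en-1-yl]hex-2-enoate (not isolated; mixture of isomers at the two dioxolane stereocentres) | C/C(I)=C/CC/C(C(=O)OCC)=C\CC[C@H](CO[Si](c1ccccc1)(c1ccccc1)C(C)(C)C)C1OC(C=C)C(C)(C)O1 | intermediate
19 | ethyl (2E,6R)-6-{[(tert-butyldiphenylsilyl)oxy]methyl}-6-[(2R,4R)-4-formyl-5,5-dimethyloxolan-2-yl]-2-[(Z)-4-iodopent-3-en-1-yl]hex-2-enoate | C/C(I)=C/CC/C(C(=O)OCC)=C\CC[C@H](CO[Si](c1ccccc1)(c1ccccc1)C(C)(C)C)[C@H]1C[C@@H](C=O)C(C)(C)O1 | intermediate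
20 | ethyl (2E,6R)-6-{[(tert-butyldiphenylsilyl)oxy]methyl}-6-[(2R,4S)-4-ethenyl-5,5-dimethyloxolan-2-yl]-2-[(Z)-4-iodopent-3-en-1-yl]hex-2-enoate | C/C(I)=C/CC/C(C(=O)OCC)=C\CC[C@H](CO[Si](c1ccccc1)(c1ccccc1)C(C)(C)C)[C@H]1C[C@@H](C=C)C(C)(C)O1 | intermediate
21 | B-alkyl-9-borabicyclo[3.3.1]nonane from hydroboration of the ethenyl group of 20 (boron on C13; not isolated) | C/C(I)=C/CC/C(C(=O)OCC)=C\CC[C@H](CO[Si](c1ccccc1)(c1ccccc1)C(C)(C)C)[C@H]1C[C@@H](CCB2C3CCCC2CCC3)C(C)(C)O1 | intermediate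
22 | ethyl (1R,3R,4R,7E,11Z)-18-[(tert-butyldiphenylsilyl)oxy]-3,15-epoxycembra-7,11-dien-19-oate | C/C1=C/CC/C(C(=O)OCC)=C\CC[C@H](CO[Si](c2ccccc2)(c2ccccc2)C(C)(C)C)[C@H]2C[C@@H](CC1)C(C)(C)O2 | intermediate
23 | (1R,3R,4R,7E,11Z)-18-[(tert-butyldiphenylsilyl)oxy]-3,15-epoxycembra-7,11-dien-19-ol | C/C1=C/CC/C(CO)=C\CC[C@H](CO[Si](c2ccccc2)(c2ccccc2)C(C)(C)C)[C@H]2C[C@@H](CC1)C(C)(C)O2 | intermediate
24 | (1R,3R,4R,7E,11Z)-18-[(tert-butyldiphenylsilyl)oxy]-3,15-epoxycembra-7,11-dien-19-al | C/C1=C/CC/C(C=O)=C\CC[C@H](CO[Si](c2ccccc2)(c2ccccc2)C(C)(C)C)[C@H]2C[C@@H](CC1)C(C)(C)O2 | intermediate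
25 | (1R,3R,4R,7E,11Z)-18-hydroxy-3,15-epoxycembra-7,11-dien-19-al | C/C1=C/CC/C(C=O)=C\CC[C@H](CO)[C@H]2C[C@@H](CC1)C(C)(C)O2 | intermediate
26 | 3-{[(1R,3R,4R,7E,11Z)-19-oxo-3,15-epoxycembra-7,11-dien-18-yl]oxy}-3-oxopropanoic acid (CNP0170412.1) | C/C1=C/CC/C(C=O)=C\CC[C@H](COC(=O)CC(=O)O)[C@H]2C[C@@H](CC1)C(C)(C)O2 | target

Total step count: 19. Longest linear sequence: 14 steps (steps 1–4, 9–11 and 13–19).

Steps most likely to fail

Step 13. The addition to the oxocarbenium ion may show poor facial selectivity with respect to C4, because the two C4 substituents differ only modestly in size, and the α-branched aldehyde may enolise under the Lewis acid. The fallback sets out from 15 and comes back at 20. Reagent-controlled allylboration of 15 with (+)-B-allyldiisopinocampheylborane (Et2O, −78 °C; then NaOH/H2O2), which should deliver allyl to the Re face, gives the homoallylic alcohol F1 with C3 fixed. Cross-metathesis with allyltrimethylsilane (second-generation Grubbs catalyst, CH2Cl2, 40 °C) gives the (E)-allylsilane F2. 2-Methoxypropene with pyridinium 4-toluenesulfonate gives the mixed ketal F3, which with Me3SiOTf at −78 °C ionises to the oxocarbenium ion; the allylsilane closes the oxolane onto it with loss of silicon and gives 20, so steps 13 and 14 are bypassed.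

Step 15. Ring closure may lose out to oligomerisation, protodeboronation or slow transmetalation of the hindered alkylborane. The fallback sets out from 20 and comes back at 22. Hydroboration with 9-BBN-H and oxidation with NaBO3 give the primary alcohol F4, and I2, PPh3 and imidazole give the primary iodide F5. Activated Zn dust in THF at 40 °C should insert only into the sp3 carbon–iodine bond and give the alkylzinc iodide F6, which is added slowly to Pd(PPh3)4 in THF/DMF at 50 °C, so that an intramolecular Negishi coupling with the vinyl iodide closes the ring without base or water.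

Step 19. Meldrum's acid may condense with the enal (Knoevenagel reaction), or the enal may degrade on heating. The fallback sets out from 25 and comes back at 26. Esterification with 3-(allyloxy)-3-oxopropanoic acid (EDC hydrochloride, DMAP, CH2Cl2, 0 °C) gives the allyl malonate F7; Pd(PPh3)4 with sodium 4-toluenesulfinate in THF/MeOH at 23 °C removes the allyl group under neutral conditions and gives 26 after mild acidification.

Further compounds
F1 | step 13 | ethyl (2E,6R)-6-{[(tert-butyldiphenylsilyl)oxy]methyl}-6-[(R)-1-hydroxybut-3-en-1-yl]-2-[(Z)-4-iodopent-3-en-1-yl]hex-2-enoate | C/C(I)=C/CC/C(C(=O)OCC)=C\CC[C@H](CO[Si](c1ccccc1)(c1ccccc1)C(C)(C)C)[C@H](O)CC=C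
F2 | step 13 | ethyl (2E,6R)-6-{[(tert-butyldiphenylsilyl)oxy]methyl}-6-[(R,E)-1-hydroxy-5-(trimethylsilyl)pent-3-en-1-yl]-2-[(Z)-4-iodopent-3-en-1-yl]hex-2-enoate | C/C(I)=C/CC/C(C(=O)OCC)=C\CC[C@H](CO[Si](c1ccccc1)(c1ccccc1)C(C)(C)C)[C@H](O)C/C=C/C[Si](C)(C)C
F3 | step 13 | 2-methoxypropan-2-yl ether of F2 (mixed ketal, not isolated) | C/C(I)=C/CC/C(C(=O)OCC)=C\CC[C@H](CO[Si](c1ccccc1)(c1ccccc1)C(C)(C)C)[C@H](OC(C)(C)OC)C/C=C/C[Si](C)(C)C
F4 | step 15 | primary alcohol from anti-Markovnikov hydration of the ethenyl group of 20 (2-hydroxyethyl on the oxolane) | C/C(I)=C/CC/C(C(=O)OCC)=C\CC[C@H](CO[Si](c1ccccc1)(c1ccccc1)C(C)(C)C)[C@H]1C[C@@H](CCO)C(C)(C)O1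
F5 | step 15 | primary iodide from F4 (2-iodoethyl on the oxolane) | C/C(I)=C/CC/C(C(=O)OCC)=C\CC[C@H](CO[Si](c1ccccc1)(c1ccccc1)C(C)(C)C)[C@H]1C[C@@H](CCI)C(C)(C)O1
F6 | step 15 | alkylzinc iodide from F5 (not isolated) | C/C(I)=C/CC/C(C(=O)OCC)=C\CC[C@H](CO[Si](c1ccccc1)(c1ccccc1)C(C)(C)C)[C@H]1C[C@@H](CC[Zn]I)C(C)(C)O1
F7 | step 19 | allyl (1R,3R,4R,7E,11Z)-19-oxo-3,15-epoxycembra-7,11-dien-18-yl malonate | C/C1=C/CC/C(C=O)=C\CC[C@H](COC(=O)CC(=O)OCC=C)[C@H]2C[C@@H](CC1)C(C)(C)O2
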